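**Strategy**

Ring C is cut at C4–C4a and O1–C2, which turns the isoflavone into an aryl ester: the 3-methoxy-2-arylacrylate of 2,4-diprenylphloroglucinol. The key step uses the fact that C4a is the only unsubstituted carbon of ring A and lies between two symmetry-equivalent oxygens, the future O1 and 5-OH. Light shifts the acyl group from oxygen to C4a, and either flanking hydroxyl then displaces methoxide at C2, so a single neutral operation makes both bonds and ring C while no acid touches the prenyl groups. Precursor 20 is the monoester of free triol 8 with the bis-MOM ring B acid 19; only two MOM groups remain to be removed.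

Key step: step 12

Assumption: prenyl = 3-methylbut-2-en-1-yl and MOM = methoxymethyl throughout; the acrylate is carried as the E isomer, and should light interconvert E and Z in 20 or 21 this is without consequence, because C2 loses its geometry when ring C closes. The ester bond of 20 is made by carbodiimide coupling of the free acid and not through an acid chloride, since HCl would endanger the MOM acetals and the prenyl double bonds.

**Route**

Step 1
Reactants: 1 phloroglucinol
Product: 2 1,3,5-tris(methoxymethoxy)benzene
Conditions: NaH, MOMCl, DMF, 0 °C → rt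
Reagents that add atoms: chloromethyl methyl ether, COCCl
Why: Williamson-type O-alkylation of the triphenoxide with the hard electrophile MOMCl masks all three hydroxyls as acetals that later direct ring lithiation.

Step 2
Reactants: 2 1,3,5-tris(methoxymethoxy)benzene; 3 prenyl bromide (1-bromo-3-methylbut-2-ene)
Product: 5 1,3,5-tris(methoxymethoxy)-2-(3-methylbut-2-en-1-yl)benzene, via aryllithium 4 (not isolated)
Conditions: n-BuLi, THF, 0 °C → rt; then 3, 0 °C → rt
Reagents that add atoms: none
Why: Directed ortho-metalation removes a ring proton flanked by two chelating OMOM groups (all three positions are equivalent), and the aryllithium is alkylated at the primary carbon of the allylic bromide (SN2).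

Step 3
Reactants: 5 1,3,5-tris(methoxymethoxy)-2-(3-methylbut-2-en-1-yl)benzene; 3 prenyl bromide
Product: 7 1,3,5-tris(methoxymethoxy)-2,4-bis(3-methylbut-2-en-1-yl)benzene, via aryllithium 6 (not isolated)
Conditions: n-BuLi, THF, 0 °C; then 3, 0 °C → rt
Reagents that add atoms: none
Why: The same directed ortho-metalation and alkylation is repeated at one of the two equivalent ring positions still flanked by two OMOM groups, chelation-driven ring lithiation being faster than removal of the benzylic–allylic protons of the first prenyl group.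

Step 4
Reactants: 7 1,3,5-tris(methoxymethoxy)-2,4-bis(3-methylbut-2-en-1-yl)benzene
Product: 8 2,4-bis(3-methylbut-2-en-1-yl)benzene-1,3,5-triol (2,4-diprenylphloroglucinol)
Conditions: dilute aq. HCl, MeOH, rt, argon
Reagents that add atoms: none
Why: Acid-catalysed acetal exchange with methanol cleaves the three MOM ethers under dilute, cool conditions chosen so that the trisubstituted alkenes are not protonated, and the air-sensitive triol should be used at once.

Step 5
Reactants: 9 resorcinol
Product: 10 1,3-bis(methoxymethoxy)benzene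
Conditions: NaH, MOMCl, DMF, 0 °C → rt
Reagents that add atoms: chloromethyl methyl ether, COCCl
Why: Williamson-type O-alkylation of the diphenoxide installs two acetal groups that protect ring B and direct the two lithiations that follow.

Step 6
Reactants: 10 1,3-bis(methoxymethoxy)benzene; 3 prenyl bromide
Product: 12 1,3-bis(methoxymethoxy)-2-(3-methylbut-2-en-1-yl)benzene, via aryllithium 11 (not isolated)
Conditions: n-BuLi, THF, 0 °C → rt; then 3, 0 °C → rt
Reagents that add atoms: none
Why: Directed ortho-metalation occurs at C2, the only position flanked by both OMOM groups, and the aryllithium is alkylated by the allylic bromide at its primary carbon (SN2).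

Step 7
Reactants: 12 1,3-bis(methoxymethoxy)-2-(3-methylbut-2-en-1-yl)benzene
Product: 14 2-[2,4-bis(methoxymethoxy)-3-(3-methylbut-2-en-1-yl)phenyl]-4,4,5,5-tetramethyl-1,3,2-dioxaborolane, via aryllithium 13 (not isolated)
Conditions: s-BuLi, TMEDA, THF, −78 °C; then 2-isopropoxy-4,4,5,5-tetramethyl-1,3,2-dioxaborolane, −78 °C → rt; then H2O
Reagents that add atoms: 2-isopropoxy-4,4,5,5-tetramethyl-1,3,2-dioxaborolane, CC(C)OB1OC(C)(C)C(C)(C)O1
Why: Directed ortho-metalation at low temperature places lithium next to one OMOM group (the two such positions are equivalent) faster than the base can reach the twisted benzylic–allylic protons, and the aryllithium is trapped by the borate ester with loss of isopropoxide.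

Step 8
Reactants: 15 methyl (E)-3-methoxyacrylate
Product: 17 methyl (Z)-2-iodo-3-methoxyacrylate, via iodoacetate adduct 16 (not isolated)
Conditions: N-iodosuccinimide, AcOH, CH2Cl2, rt; then Et3N, rt
Reagents that add atoms: N-iodosuccinimide, O=C1CCC(=O)N1I
Why: Iodoacetoxylation of the electron-rich enol ether double bond (iodine at the carbon next to the ester, acetate at the oxocarbenium carbon) followed by base-induced elimination of acetic acid should give the more stable Z iodoalkene, a standard entry to 2-halo-3-methoxyacrylates.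

Step 9
Reactants: 14 aryl pinacol boronate; 17 methyl (Z)-2-iodo-3-methoxyacrylate
Product: 18 methyl (E)-2-[2,4-bis(methoxymethoxy)-3-(3-methylbut-2-en-1-yl)phenyl]-3-methoxyacrylate
Conditions: Pd(PPh3)4 (cat.), K3PO4, dioxane/H2O, 90 °C
Reagents that add atoms: none
Why: Suzuki–Miyaura coupling (oxidative addition of the alkenyl iodide to zerovalent palladium, transmetalation, reductive elimination) proceeds with retention of alkene geometry, so the Z iodide gives the E arylacrylate, the descriptor changing only through the priority rules.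

Step 10
Reactants: 18 methyl (E)-2-[2,4-bis(methoxymethoxy)-3-(3-methylbut-2-en-1-yl)phenyl]-3-methoxyacrylate
Product: 19 (E)-2-[2,4-bis(methoxymethoxy)-3-(3-methylbut-2-en-1-yl)phenyl]-3-methoxyacrylic acid
Conditions: LiOH·H2O, THF/MeOH/H2O, 40 °C; then cold 1 M HCl to pH 4
Reagents that add atoms: lithium hydroxide, [Li+].[OH-]
Why: Saponification of the methyl ester leaves the enol ether, the MOM acetals and the prenyl group untouched, and a cold, only mildly acidic work-up frees the acid without acetal loss.

Step 11
Reactants: 8 2,4-diprenylphloroglucinol; 19 ring B acrylic acid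
Product: 20 3,5-dihydroxy-2,4-bis(3-methylbut-2-en-1-yl)phenyl (E)-2-[2,4-bis(methoxymethoxy)-3-(3-methylbut-2-en-1-yl)phenyl]-3-methoxyacrylate
Conditions: 8 (3 equiv), N,N'-diisopropylcarbodiimide, DMAP (cat.), CH2Cl2, 0 °C → rt, argon
Reagents that add atoms: none
Why: Steglich esterification acylates one of the two equivalent unhindered phenols of 8, which is used in excess to hold back diester formation while the hydroxyl between the two prenyl groups is too shielded to compete, and no HCl is generated that could harm MOM or prenyl groups.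

Step 12
Reactants: 20 3,5-dihydroxy-2,4-diprenylphenyl (E)-3-methoxy-2-arylacrylate
Product: 22 euchrenone b2 2',4'-bis(methoxymethyl) ether, via Fries ketone 21 (not isolated)
Conditions: hν (300 nm lamps, Pyrex), degassed MeCN (about 2 mM), 20 °C; then Et3N (cat.), 20 °C, dark
Reagents that add atoms: none
Why: Excitation of the aryl ester cleaves the ArO–C(=O) bond homolytically to a solvent-caged phenoxyl/acyl radical pair that can recombine at carbon only at the single unsubstituted ring position, and tautomerisation of the resulting cyclohexadienone gives the ortho-hydroxyaryl ketone 21 (C4–C4a formed). The closest known reaction is the photo-Fries rearrangement of aryl cinnamates and other aryl enoates to ortho-hydroxyaryl enones, which also tolerates free phenolic hydroxyls, as in the rearrangement of hydroxyphenyl benzoates. One of the two hydroxyls flanking the new ketone then adds to the β-methoxy enone in a 6-endo-trig oxa-Michael closure and methanol is expelled (addition–elimination, O1–C2 formed), the same closure by which ortho-hydroxyaryl β-alkoxy- or β-aminovinyl ketones are routinely turned into chromones; the trace of Et3N only speeds this dark step. No stereocentre is created, and the alkene geometry is erased when C2 becomes part of the aromatic pyranone. The selectivity needed is acyl return to C4a alone, which the substrate secures because the other ortho carbon and the para carbon already carry prenyl groups, and the two ring-closing hydroxyls are interchangeable by the mirror symmetry of ring A, so a single isoflavone should result. The neutral, room-temperature conditions spare the MOM ethers and all three prenyl groups, which an acid-mediated C-acylation of the prenylated phloroglucinol would not.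

Step 13
Reactants: 22 euchrenone b2 2',4'-bis(methoxymethyl) ether
Product: 23 euchrenone b2
Conditions: 3 M aq. HCl, MeOH, 40 °C, argon
Reagents that add atoms: none
Why: Acid-catalysed acetal exchange with methanol removes the two MOM groups, a customary last step for prenylated isoflavones in which the modest acid strength and short exposure disfavour addition of a phenol to a prenyl double bond.

**Compound list**

1 | phloroglucinol (benzene-1,3,5-triol) | Oc1cc(O)cc(O)c1 | starting material
2 | 1,3,5-tris(methoxymethoxy)benzene | COCOc1cc(OCOC)cc(OCOC)c1 | intermediate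
3 | prenyl bromide (1-bromo-3-methylbut-2-ene) | CC(C)=CCBr | starting material
4 | [2,4,6-tris(methoxymethoxy)phenyl]lithium (formed in situ) | [Li]c1c(OCOC)cc(OCOC)cc1OCOC | intermediate
5 | 1,3,5-tris(methoxymethoxy)-2-(3-methylbut-2-en-1-yl)benzene | COCOc1cc(OCOC)c(CC=C(C)C)c(OCOC)c1 | intermediate
6 | [2,4,6-tris(methoxymethoxy)-3-(3-methylbut-2-en-1-yl)phenyl]lithium (formed in situ) | [Li]c1c(OCOC)cc(OCOC)c(CC=C(C)C)c1OCOC | intermediate
7 | 1,3,5-tris(methoxymethoxy)-2,4-bis(3-methylbut-2-en-1-yl)benzene | COCOc1cc(OCOC)c(CC=C(C)C)c(OCOC)c1CC=C(C)C | intermediate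
8 | 2,4-bis(3-methylbut-2-en-1-yl)benzene-1,3,5-triol (2,4-diprenylphloroglucinol) | Oc1cc(O)c(CC=C(C)C)c(O)c1CC=C(C)C | intermediate
9 | resorcinol (benzene-1,3-diol) | Oc1cccc(O)c1 | starting material
10 | 1,3-bis(methoxymethoxy)benzene | COCOc1cccc(OCOC)c1 | intermediate
11 | [2,6-bis(methoxymethoxy)phenyl]lithium (formed in situ) | [Li]c1c(OCOC)cccc1OCOC | intermediate
12 | 1,3-bis(methoxymethoxy)-2-(3-methylbut-2-en-1-yl)benzene | COCOc1cccc(OCOC)c1CC=C(C)C | intermediate
13 | [2,4-bis(methoxymethoxy)-3-(3-methylbut-2-en-1-yl)phenyl]lithium (formed in situ) | [Li]c1ccc(OCOC)c(CC=C(C)C)c1OCOC | intermediate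
14 | 2-[2,4-bis(methoxymethoxy)-3-(3-methylbut-2-en-1-yl)phenyl]-4,4,5,5-tetramethyl-1,3,2-dioxaborolane | CC1(C)OB(OC1(C)C)c1ccc(OCOC)c(CC=C(C)C)c1OCOC | intermediate
15 | methyl (E)-3-methoxyacrylate | CO/C=C/C(=O)OC | starting material
16 | methyl 3-acetoxy-2-iodo-3-methoxypropanoate (racemic mixture of diastereomers, formed in situ) | COC(OC(C)=O)C(I)C(=O)OC | intermediate
17 | methyl (Z)-2-iodo-3-methoxyacrylate | CO/C=C(\I)C(=O)OC | intermediate
18 | methyl (E)-2-[2,4-bis(methoxymethoxy)-3-(3-methylbut-2-en-1-yl)phenyl]-3-methoxyacrylate | CO/C=C(/C(=O)OC)c1ccc(OCOC)c(CC=C(C)C)c1OCOC | intermediate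
19 | (E)-2-[2,4-bis(methoxymethoxy)-3-(3-methylbut-2-en-1-yl)phenyl]-3-methoxyacrylic acid | CO/C=C(/C(=O)O)c1ccc(OCOC)c(CC=C(C)C)c1OCOC | intermediate
20 | 3,5-dihydroxy-2,4-bis(3-methylbut-2-en-1-yl)phenyl (E)-2-[2,4-bis(methoxymethoxy)-3-(3-methylbut-2-en-1-yl)phenyl]-3-methoxyacrylate | CO/C=C(/C(=O)Oc1cc(O)c(CC=C(C)C)c(O)c1CC=C(C)C)c1ccc(OCOC)c(CC=C(C)C)c1OCOC | intermediate
21 | (E)-2-[2,4-bis(methoxymethoxy)-3-(3-methylbut-2-en-1-yl)phenyl]-3-methoxy-1-[2,4,6-trihydroxy-3,5-bis(3-methylbut-2-en-1-yl)phenyl]prop-2-en-1-one (formed in situ) | CO/C=C(/C(=O)c1c(O)c(CC=C(C)C)c(O)c(CC=C(C)C)c1O)c1ccc(OCOC)c(CC=C(C)C)c1OCOC | intermediate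
22 | 3-[2,4-bis(methoxymethoxy)-3-(3-methylbut-2-en-1-yl)phenyl]-5,7-dihydroxy-6,8-bis(3-methylbut-2-en-1-yl)-4H-chromen-4-one (euchrenone b2 2',4'-bis(methoxymethyl) ether) | CC(C)=CCc1c(OCOC)ccc(-c2coc3c(CC=C(C)C)c(O)c(CC=C(C)C)c(O)c3c2=O)c1OCOC | intermediate
23 | euchrenone b2, 3-[2,4-dihydroxy-3-(3-methylbut-2-en-1-yl)phenyl]-5,7-dihydroxy-6,8-bis(3-methylbut-2-en-1-yl)-4H-chromen-4-one | CC(C)=CCc1c(O)ccc(-c2coc3c(CC=C(C)C)c(O)c(CC=C(C)C)c(O)c3c2=O)c1O | target

**Step count and risks**

Total step count: 13. Longest linear sequence: 8 steps (5, 6, 7, 9, 10, 11, 12, 13, from resorcinol).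

Steps most likely to fail:

1. Step 12. The radical pair may leave the solvent cage before it recombines, so that the ester is merely cleaved back to the phenol. An excited free phenol may add its O–H across a neighbouring prenyl double bond. The accumulating isoflavone may absorb the light and stall the conversion. The fallback builds ring C without light and joins ring B by cross-coupling; it sets out from 7 and returns to the route at 23. The last ring proton of 7 is removed with n-BuLi in THF at 0 °C to give [2,4,6-tris(methoxymethoxy)-3,5-diprenylphenyl]lithium F1, which is acetylated with N-methoxy-N-methylacetamide to 2,4,6-tris(methoxymethoxy)-3,5-diprenylacetophenone F2. Brief treatment with dilute HCl in MeOH at 0 °C removes one of the two carbonyl-flanking MOM groups, the hydrogen-bonded product being slow to lose the second, and should give 2-hydroxy-4,6-bis(methoxymethoxy)-3,5-diprenylacetophenone F3. Heating with Me2NCH(OMe)2 gives the enaminone (E)-3-(dimethylamino)-1-[2-hydroxy-4,6-bis(methoxymethoxy)-3,5-diprenylphenyl]prop-2-en-1-one F4. Iodine in CHCl3/pyridine closes F4 to 3-iodo-5,7-bis(methoxymethoxy)-6,8-diprenylchromen-4-one F5; iodine adds only reversibly to the prenyl alkenes and is washed out with thiosulfate. Suzuki–Miyaura coupling of F5 with boronate 14 (Pd(PPh3)4, Na2CO3, DME/H2O) gives euchrenone b2 tetrakis(methoxymethyl) ether F6, and HCl in MeOH as in step 13 removes all four MOM groups to reach 23.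

2. Step 11. Acylation may run on past the monoester, a slow coupling may divert the activated acid into an unreactive N-acylurea, or the electron-rich triol may oxidise under the basic coupling conditions. The fallback gives up selective monoacylation in favour of deliberate diacylation; it sets out from 8 and 19 and returns at 22. Triol 8 is acylated on both unhindered oxygens with 19 (2.2 equiv, N,N'-diisopropylcarbodiimide, DMAP) to give the diester 5-hydroxy-4,6-diprenyl-1,3-phenylene bis[(E)-2-aryl-3-methoxyacrylate] F7 (aryl = 2,4-bis(methoxymethoxy)-3-prenylphenyl). Irradiation as in step 12 can move only one acyl group to carbon, because only one ring carbon is free, giving the ortho-acyloxy Fries ketone F8 (not isolated). Its single free flanking hydroxyl closes ring C to the 5-O-acyl derivative of 22, euchrenone b2 2',4'-bis(methoxymethyl) ether 5-O-[(E)-2-aryl-3-methoxyacrylate] F9. K2CO3 in MeOH then cleaves the remaining aryl ester to give 22, and the second acyl group comes back as methyl ester 18, which can re-enter at step 10.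

3. Step 4. During acetal cleavage the acid may promote addition of a freed phenolic hydroxyl to a prenyl double bond (chroman formation), and the very electron-rich triol may oxidise in air. The fallback avoids protecting groups and acid altogether; it sets out from 1 and 3 and returns at 8. Phloroglucinol 1, in excess, is C-alkylated with 3 in cold aqueous KOH (phenoxide C-alkylation in a protic medium) to give 2-prenylphloroglucinol F10. A second C-alkylation of F10 under the same conditions gives 8 after chromatographic removal of over-alkylated and geminally dialkylated material. This is poorer in throughput but uses bulk materials.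

**Further compounds**

F1 | step 12 | [2,4,6-tris(methoxymethoxy)-3,5-bis(3-methylbut-2-en-1-yl)phenyl]lithium | [Li]c1c(OCOC)c(CC=C(C)C)c(OCOC)c(CC=C(C)C)c1OCOC
F2 | step 12 | 1-[2,4,6-tris(methoxymethoxy)-3,5-bis(3-methylbut-2-en-1-yl)phenyl]ethan-1-one | CC(=O)c1c(OCOC)c(CC=C(C)C)c(OCOC)c(CC=C(C)C)c1OCOC
F3 | step 12 | 1-[2-hydroxy-4,6-bis(methoxymethoxy)-3,5-bis(3-methylbut-2-en-1-yl)phenyl]ethan-1-one | CC(=O)c1c(O)c(CC=C(C)C)c(OCOC)c(CC=C(C)C)c1OCOC
F4 | step 12 | (E)-3-(dimethylamino)-1-[2-hydroxy-4,6-bis(methoxymethoxy)-3,5-bis(3-methylbut-2-en-1-yl)phenyl]prop-2-en-1-one | CN(C)/C=C/C(=O)c1c(O)c(CC=C(C)C)c(OCOC)c(CC=C(C)C)c1OCOC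
F5 | step 12 | 3-iodo-5,7-bis(methoxymethoxy)-6,8-bis(3-methylbut-2-en-1-yl)-4H-chromen-4-one | O=c1c(I)coc2c(CC=C(C)C)c(OCOC)c(CC=C(C)C)c(OCOC)c12
F6 | step 12 | 3-[2,4-bis(methoxymethoxy)-3-(3-methylbut-2-en-1-yl)phenyl]-5,7-bis(methoxymethoxy)-6,8-bis(3-methylbut-2-en-1-yl)-4H-chromen-4-one | CC(C)=CCc1c(OCOC)ccc(-c2coc3c(CC=C(C)C)c(OCOC)c(CC=C(C)C)c(OCOC)c3c2=O)c1OCOC
F7 | step 11 | 5-hydroxy-4,6-bis(3-methylbut-2-en-1-yl)-1,3-phenylene bis{(E)-2-[2,4-bis(methoxymethoxy)-3-(3-methylbut-2-en-1-yl)phenyl]-3-methoxyacrylate} | CO/C=C(/C(=O)Oc1cc(OC(=O)/C(=C/OC)c2ccc(OCOC)c(CC=C(C)C)c2OCOC)c(CC=C(C)C)c(O)c1CC=C(C)C)c1ccc(OCOC)c(CC=C(C)C)c1OCOC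
F8 | step 11 | 3,5-dihydroxy-2-{(E)-2-[2,4-bis(methoxymethoxy)-3-(3-methylbut-2-en-1-yl)phenyl]-3-methoxyacryloyl}-4,6-bis(3-methylbut-2-en-1-yl)phenyl (E)-2-[2,4-bis(methoxymethoxy)-3-(3-methylbut-2-en-1-yl)phenyl]-3-methoxyacrylate | CO/C=C(/C(=O)c1c(O)c(CC=C(C)C)c(O)c(CC=C(C)C)c1OC(=O)/C(=C/OC)c1ccc(OCOC)c(CC=C(C)C)c1OCOC)c1ccc(OCOC)c(CC=C(C)C)c1OCOC
F9 | step 11 | 3-[2,4-bis(methoxymethoxy)-3-(3-methylbut-2-en-1-yl)phenyl]-7-hydroxy-6,8-bis(3-methylbut-2-en-1-yl)-4-oxo-4H-chromen-5-yl (E)-2-[2,4-bis(methoxymethoxy)-3-(3-methylbut-2-en-1-yl)phenyl]-3-methoxyacrylate | CO/C=C(/C(=O)Oc1c(CC=C(C)C)c(O)c(CC=C(C)C)c2occ(-c3ccc(OCOC)c(CC=C(C)C)c3OCOC)c(=O)c12)c1ccc(OCOC)c(CC=C(C)C)c1OCOC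
F10 | step 4 | 2-(3-methylbut-2-en-1-yl)benzene-1,3,5-triol | CC(C)=CCc1c(O)cc(O)cc1O
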